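If a chiral catalyst is charged below the level of an impurity that destroys it, I wanted to know how far the flask gets before the catalyst dies.

    coupling partner + catalyst intermediate B → free catalyst + right-handed product (k1 = 220 M⁻¹ s⁻¹)
    coupling partner → decomposed reagent (k2 = 0.032 s⁻¹)
    coupling partner + catalyst intermediate A → free catalyst + left-handed product (k3 = 550 M⁻¹ s⁻¹)
    free catalyst + impurity → spent catalyst (k4 = 85000 M⁻¹ s⁻¹)
    free catalyst + right-handed substrate ⇌ catalyst intermediate B (K5 = 150 M⁻¹, k5 = 2200 M⁻¹ s⁻¹)
    free catalyst + left-handed substrate ⇌ catalyst intermediate A (K6 = 54 M⁻¹, k6 = 85000 M⁻¹ s⁻¹)

left-handed substrate 0.15 M; coupling partner 0.165 M; free catalyst 0.17 mM; impurity 0.20 mM; right-handed substrate 0.15 M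

- free catalyst is single-handed; left-handed substrate and right-handed substrate are mirror images of each other, charged as a racemate, each of them at the stated concentration
- charge of left-handed substrate (flask): 0.15 M

1. the form that holds most of the catalyst when 5.0 % of the left-handed substrate and right-handed substrate together are converted (catalyst intermediate A / catalyst intermediate B / spent catalyst / free catalyst)
2. its share of the catalyst then
3. factor on the rate of making left-handed product when 5.0 % of the left-handed substrate and right-handed substrate together are converted if coupling partner is charged twice over
4. factor on the rate when 5.0 % of the left-handed substrate and right-handed substrate together are converted if free catalyst is charged at 0.80 mM instead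

I began with the balance of the reagent charged in the smaller amount. In the poisoning step free catalyst is charged in the smaller amount, 0.17 mM against 0.20 mM of impurity, and each catalyst lost takes one impurity with it. The impurity excess, 0.0300 mM, is the impurity charged minus the catalyst charged.

In one extreme version the impurity catches the catalyst at once, so no product forms and the excess stands unbound. In the other there is no impurity, and the coupling partner sets a ceiling of 55.0 % conversion while also decaying with a half-life of 0.361 min.

The real flask lies between these. Capture by left-handed substrate, set against the release and coupling of catalyst intermediate A, gives 7.66 of catalyst intermediate A per free catalyst at the charges, and capture by right-handed substrate, set against the same two exits of catalyst intermediate B, gives 6.47 of catalyst intermediate B. That gives 54.7 turnovers per catalyst lost at the start.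

As the impurity thins, the loss slows towards the excess. With the coupling partner held at its charge, I reckoned 10.9 mM of product times ln(impurity charged over live catalyst plus excess). This leaves 0.0208 mM live at 5.0 % conversion, so 87.8 % is spent. My reckoning stopped there.

The forecast said spent catalyst at 92 %, a higher share than mine, with factors of 12 for doubled coupling partner and 60 for the larger catalyst charge, on the ground that “The impurity outnumbers the catalyst and kills it within seconds”.

The simulation gave spent catalyst at 92.4 %, with factors of 13.4 and 64.7.

The excess is 15.0 % of the impurity charged, and at 3.00 min the flask held 15 % of its impurity unbound, with spent catalyst at 100 % and 92 % of the left-handed substrate and 97 % of the right-handed substrate remaining. In the flask charged at 0.80 mM the sign reverses: catalyst exceeds impurity by 0.600 mM, which is 46.4 times the 0.0129 mM unspent in the first flask at 5.0 % conversion, and the rate there rose by a factor of 64.7.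

All constants are assumed; the rest is arithmetic.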